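Assumption: the target SMILES has no stereo descriptor, and the molecule has no stereocentre and no stereogenic double bond. It is achiral, so the demand for a single enantiomer needs no stereocontrolled step.

## Structural features

The target 10 is 1-(3,4-dihydroxyphenyl)icosan-5-one. It has one benzene ring (C1′–C6′) with hydroxyl groups at C3′ and C4′ and an unbranched C20 chain at C1′. The chain holds a single ketone at C5; C1–C4 form an unfunctionalised four-methylene tether to the ring, and C6–C20 form a pentadecyl tail. The fragile group is the catechol. It is easily oxidised to the o-quinone, donates hydrogen atoms readily and chelates metals, so it must be masked in radical or transition-metal steps. The ketone is flanked by two almost identical methylene groups (C4 and C6). Its position therefore cannot be set or corrected by late enolate chemistry, and positional isomers or homologues of so waxy a compound would be very hard to separate. The real difficulty is connectivity: arene and carbonyl group stand in a remote relation, and C2 and C3 are activated by neither. The key step exploits two facts. First, C3–C4–C5(=O) is the ring-opened form of a symmetrical 1-substituted cyclopropanol whose carbinol carbon is C1 of palmitic acid. Second, aryl–C1–C2 is a dihydrocaffeic acid unit that has lost CO2, so the two pieces meet at the "silent" C2–C3 bond.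

## Logic of the disconnections

**10 back to 8 (through 9).** The last forward step cuts the two O–CH3 bonds at O3′ and O4′.
- Reason: a free catechol would quench radical 7 by hydrogen transfer and would bind nickel.
- Gain: the skeleton is not simplified, but the aryl piece 5 is commercial with these ethers already in place.
- Demand: the ether cleavage must spare the C5 ketone, and 10 must be kept from air.

**8 back to 4 and 6 (through 7).** The C2–C3 bond is cut. In the same backward operation C3 is tied to C5, so that C3–C4–C5 becomes a three-membered ring and the ketone a tertiary carbinol, while C2 receives an activated carboxyl group.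
- Reason: this bond lies at the centre of the tether, where no polar activation exists. In 4, C3 (normally an acceptor position β to the carbonyl group) becomes a donor, a homoenolate polarity reversal. C2 is addressed as a radical.
- Gain: a C28 compound falls into a C18 piece and a C11 piece, each one step from a commodity chemical. The ketone position is fixed by the carbinol carbon of 4.
- In one sentence, the route is the decarboxylative coupling of 6 with the ring-opened form of 4 at C2–C3. That sentence does not fit a carbonyl addition next to C5, which is what would be drawn first.
- Demand: a cross-selective C(sp3)–C(sp3) coupling that outruns β-hydride elimination.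

**4 back to 1 and 2 (through 3).** The C3–C5 and C4–C5 bonds of the ring are cut.
- Reason: C5 is the ester carbon of 1, and the C3–C4 unit is the ethyl group of 2 used as a 1,2-dicarbanion equivalent.
- Gain: both components are bulk chemicals, and the whole C5–C20 segment is bought.
- Demand: the titanium cycle must outrun direct addition of 2 to the ester.

**6 back to 5.** The acyl C–O bond of the N-acyloxyphthalimide is cut.
- Reason: the carboxyl group of 5 marks C2 as the radical site and leaves as CO2.
- Gain: 5 is commercial and already holds ring, ethers, C1 and C2.
- Demand: a mild esterification only.

## Other disconnections considered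

**Alternative 1:** (the first that comes to mind) cut C5–C6 next to the carbonyl carbon. The forward key step is acyl substitution of the Weinreb amide N-methoxy-N-methyl-5-(3,4-dimethoxyphenyl)pentanamide A1 with pentadecylmagnesium bromide A2, which gives 8.
- The cut removes only the featureless tail. Aryl ring, four methylenes and carbonyl carbon all remain in A1.
- The parent acid of A1, 5-(3,4-dimethoxyphenyl)pentanoic acid A3, must first be built by Friedel–Crafts acylation, benzylic deoxygenation and amidation.
- The longest linear sequence would be five to six steps against three, and a long-chain Grignard reagent prone to Wurtz-type homocoupling is needed in stoichiometric amount.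
- This is the default route and fails the first test.

**Alternative 2:** cut the C1′–C1 bond. The forward key step is a chain-walking (redox-relay) Heck arylation of racemic icos-1-en-5-ol A4 with 4-iodo-1,2-dimethoxybenzene A5. Palladium migrates from C2 to C5 and releases 8.
- The plan has one step fewer in total and the same longest linear sequence.
- However, A4 is itself made by a classical carbonyl addition at C5, so the position of the oxygen is still set in the conventional way.
- The key step needs three selectivities that the substrate does not secure:
  - terminal rather than internal arylation of an unbiased alkene;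
  - first β-hydride elimination towards C3 rather than towards the benzylic C1–H, although the latter gives a conjugated electron-rich styrene;
  - three migrations without dissociation of palladium.
- Each failure leaves a positional isomer that is hard to remove from waxy 8. In the chosen plan no isomer can arise.

**Alternative 3:** cut the same C2–C3 bond, but homolytically on both sides. The forward key step is a mixed Kolbe electrolysis of 5 with 4-oxononadecanoic acid A6, which gives 8.
- Both radicals are born at the same anode by the same mechanism, so coupling is statistical and the two symmetrical dimers are unavoidable.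
- The dimethoxyarene of 5 is oxidised at a potential well below that needed for carboxylate discharge, so ring oxidation should compete.
- A6 still has to be made.
- The chosen plan keeps the bond but activates the two partners by orthogonal mechanisms, which builds in cross-selectivity.

Key step: step 3

## Route

Numbering rule: compounds whose carbon atoms end up in 10, and everything made from them, are numbered. Pure activating or cleaving reagents are given by name and SMILES in the step.

Step 1
Reactants: 1 methyl hexadecanoate (methyl palmitate); 2 ethylmagnesium bromide
Product: 4 1-pentadecylcyclopropan-1-ol, via magnesium cyclopropanolate 3 (not isolated)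
Conditions: 2 (2.4 equiv, slow addition), Ti(OiPr)4 (15 mol %), Et2O/THF, 0 °C to rt; then H2O, 0 °C, filtration through Celite
Reagents that add atoms: ethylmagnesium bromide (2), CC[Mg]Br
Why: Kulinkovich cyclopropanation: 2 and the titanium alkoxide give a titanacyclopropane (with loss of ethane) that acts as a 1,2-dicarbanion and adds twice to the ester carbon of 1 with expulsion of methoxide, and unbranched fatty esters are standard substrates. Slow addition of 2 keeps direct Grignard addition behind the titanium cycle, and no stereocentre is formed.

Step 2
Reactants: 5 3-(3,4-dimethoxyphenyl)propanoic acid
Product: 6 1,3-dioxoisoindolin-2-yl 3-(3,4-dimethoxyphenyl)propanoate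
Conditions: N-hydroxyphthalimide (1.05 equiv), DIC (1.1 equiv), DMAP (5 mol %), CH2Cl2, rt
Reagents that add atoms: N-hydroxyphthalimide, O=C1c2ccccc2C(=O)N1O
Why: Steglich-type carbodiimide esterification of a primary carboxylic acid with the acidic N–OH group. The dimethoxyarene is inert, and the redox-active ester should be obtained pure by filtration of the urea and recrystallisation.

Step 3
Reactants: 4 1-pentadecylcyclopropan-1-ol; 6 1,3-dioxoisoindolin-2-yl 3-(3,4-dimethoxyphenyl)propanoate
Product: 8 1-(3,4-dimethoxyphenyl)icosan-5-one, via arylethyl radical 7 (not isolated)
Conditions: 4 (1.5 equiv), Ni(acac)2 (10 mol %), dtbbpy (12 mol %), Et3N (1.5 equiv), DMA, 40 °C, Ar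
Reagents that add atoms: none
Why: This is a nickel-catalysed decarboxylative β-alkylation of a cyclopropanol-derived homoenolate with a redox-active ester, a known C(sp3)–C(sp3) coupling closely related to decarboxylative Negishi alkyl–alkyl coupling. Alkoxide exchange places 4 on Ni(II), and strain-driven two-electron β-carbon elimination opens the ring to a carbonyl-chelated Ni–CH2CH2C(=O)C15H31 homoenolate, which unveils the C5 ketone and makes C3 the donor carbon. A Ni(I) species reduces 6 by one electron, and N–O cleavage with loss of CO2 gives the primary radical 7 and phthalimide anion, which takes up the carbinol proton. Capture of 7 by the Ni(II) homoenolate gives a Ni(III) dialkyl whose fast reductive elimination forms the C2–C3 bond of 8 and returns Ni(I), so the step is redox-neutral and needs no metal reductant. No ring is closed and no stereocentre is formed; the only ring event is the opening of the three-membered ring. Regioselectivity of the opening is no issue because the two ring CH2 groups of 4 are equivalent, and the 1,2-aryl shift open to 7 is degenerate because C1 and C2 are both CH2. The step needs cross-selectivity, and this is secured because the partners are activated by orthogonal mechanisms (two-electron β-carbon elimination against one-electron reduction), so neither can take the place of the other at nickel. The main competitors are β-hydride elimination of the homoenolate, held back by the five-membered O-chelate and the bidentate ligand, and O-acylation of the tertiary alkoxide by 6, held back by steric hindrance and the weak amine base.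

Step 4
Reactants: 8 1-(3,4-dimethoxyphenyl)icosan-5-one
Product: 10 1-(3,4-dihydroxyphenyl)icosan-5-one, via cyclic bromoborate 9 (not isolated)
Conditions: BBr3 (3.5 equiv), CH2Cl2, −78 °C to 0 °C, Ar; then degassed H2O, 0 °C
Reagents that add atoms: none
Why: Lewis-acid cleavage of aryl methyl ethers: BBr3 binds each ether oxygen and bromide attacks the methyl group (SN2), which gives the five-membered cyclic bromoborate 9, whose B and Br come from BBr3 and leave again on hydrolysis. One extra equivalent allows for reversible complexation of the C5 ketone, which has no leaving group and returns unchanged on hydrolysis, and degassed work-up protects the catechol from air.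

## Compound list

1 | methyl hexadecanoate (methyl palmitate) | CCCCCCCCCCCCCCCC(=O)OC | starting material
2 | ethylmagnesium bromide | CC[Mg]Br | starting material
3 | bromomagnesium 1-pentadecylcyclopropan-1-olate | CCCCCCCCCCCCCCCC1(CC1)O[Mg]Br | intermediate (not isolated)
4 | 1-pentadecylcyclopropan-1-ol | CCCCCCCCCCCCCCCC1(O)CC1 | intermediate
5 | 3-(3,4-dimethoxyphenyl)propanoic acid | COc1ccc(CCC(=O)O)cc1OC | starting material
6 | 1,3-dioxoisoindolin-2-yl 3-(3,4-dimethoxyphenyl)propanoate | COc1ccc(CCC(=O)ON2C(=O)c3ccccc3C2=O)cc1OC | intermediate
7 | 2-(3,4-dimethoxyphenyl)ethyl radical | [CH2]Cc1ccc(OC)c(OC)c1 | intermediate (not isolated)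
8 | 1-(3,4-dimethoxyphenyl)icosan-5-one | CCCCCCCCCCCCCCCC(=O)CCCCc1ccc(OC)c(OC)c1 | intermediate
9 | 1-(2-bromo-1,3,2-benzodioxaborol-5-yl)icosan-5-one | CCCCCCCCCCCCCCCC(=O)CCCCc1ccc2OB(Br)Oc2c1 | intermediate (not isolated)
10 | 1-(3,4-dihydroxyphenyl)icosan-5-one (achiral) | CCCCCCCCCCCCCCCC(=O)CCCCc1ccc(O)c(O)c1 | target

## Step count and least certain steps

Total step count: 4. Longest linear sequence: 3 (1 → 4 → 8 → 10, or equally 5 → 6 → 8 → 10).

**Step 3 (key step).**
- What may go wrong: the nickel homoenolate decays by β-hydride elimination before it captures 7, and 7 is then lost by hydrogen abstraction or dimerisation. Acyl transfer from 6 to the alkoxide of 4 is a second drain.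
- Why: the bimolecular radical capture at a low concentration of catalyst must compete with fast unimolecular and radical–radical processes.
- Fallback: invert the polarity at C3 and form the same bond by radical conjugate addition. The fallback sets out from 4 and 6. Ring-opening bromination of 4 with N-bromosuccinimide gives 1-bromooctadecan-3-one F1. Triethylamine then eliminates HBr to give octadec-1-en-3-one F2. A reductive decarboxylative Giese addition of 6 to F2 (Ru(bpy)3(PF6)2, Hantzsch ester, iPr2NEt, blue light) comes back to the route at 8.

**Step 4.**
- What may go wrong: incomplete cleavage of the second ether, Lewis-acid-promoted enolisation and self-condensation at the ketone, and air oxidation of the catechol during work-up and chromatography.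
- Why: the ketone ties up Lewis acid, and the product is both lipophilic and easily oxidised.
- Fallback: replace ether dealkylation by ketal hydrolysis as the end game. The fallback sets out from 4 and uses a different aryl partner. Commercial 3-(3,4-dihydroxyphenyl)propanoic acid F3 is condensed with 2,2-dimethoxypropane (TsOH cat., toluene, reflux) to give 3-(2,2-dimethyl-1,3-benzodioxol-5-yl)propanoic acid F4. This acid is esterified as in step 2 to give 1,3-dioxoisoindolin-2-yl 3-(2,2-dimethyl-1,3-benzodioxol-5-yl)propanoate F5. F5 is coupled with 4 as in step 3 to give 1-(2,2-dimethyl-1,3-benzodioxol-5-yl)icosan-5-one F6. Mild hydrolysis (TFA/H2O/CH2Cl2, rt, Ar) comes back to the route at 10.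

**Step 1.**
- What may go wrong: direct double addition of 2 to the ester outruns the titanium cycle, and the cyclopropanol isomerises by ring opening during work-up.
- Why: the waxy ester dissolves poorly in cold ether, and the strained carbinol is sensitive to acid and base.
- Fallback: bypass the cyclopropanol. The fallback sets out from 1. N,O-Dimethylhydroxylamine hydrochloride and iPrMgCl (THF, −10 °C) give N-methoxy-N-methylhexadecanamide F7. Vinylmagnesium bromide, with inverse quench into cold dilute acid, gives octadec-1-en-3-one F2. The reductive decarboxylative Giese addition of 6 to F2 described above comes back to the route at 8.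

## Further compounds

F1 | step 3 | 1-bromooctadecan-3-one | CCCCCCCCCCCCCCCC(=O)CCBr
F2 | step 3 | octadec-1-en-3-one | CCCCCCCCCCCCCCCC(=O)C=C
F3 | step 4 | 3-(3,4-dihydroxyphenyl)propanoic acid | OC(=O)CCc1ccc(O)c(O)c1
F4 | step 4 | 3-(2,2-dimethyl-1,3-benzodioxol-5-yl)propanoic acid | CC1(C)Oc2ccc(CCC(=O)O)cc2O1
F5 | step 4 | 1,3-dioxoisoindolin-2-yl 3-(2,2-dimethyl-1,3-benzodioxol-5-yl)propanoate | CC1(C)Oc2ccc(CCC(=O)ON3C(=O)c4ccccc4C3=O)cc2O1
F6 | step 4 | 1-(2,2-dimethyl-1,3-benzodioxol-5-yl)icosan-5-one | CCCCCCCCCCCCCCCC(=O)CCCCc1ccc2OC(C)(C)Oc2c1
F7 | step 1 | N-methoxy-N-methylhexadecanamide | CCCCCCCCCCCCCCCC(=O)N(C)OC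
A1 | alternative 1 | N-methoxy-N-methyl-5-(3,4-dimethoxyphenyl)pentanamide | CON(C)C(=O)CCCCc1ccc(OC)c(OC)c1
A2 | alternative 1 | pentadecylmagnesium bromide | CCCCCCCCCCCCCCC[Mg]Br
A3 | alternative 1 | 5-(3,4-dimethoxyphenyl)pentanoic acid | OC(=O)CCCCc1ccc(OC)c(OC)c1
A4 | alternative 2 | icos-1-en-5-ol (racemic) | C=CCCC(O)CCCCCCCCCCCCCCC
A5 | alternative 2 | 4-iodo-1,2-dimethoxybenzene | COc1ccc(I)cc1OC
A6 | alternative 3 | 4-oxononadecanoic acid | CCCCCCCCCCCCCCCC(=O)CCC(=O)O
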